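**Retrosynthetic overview**
- The target is reached by cleaving fourteen methyl ethers of a hexameric aryl ether. Rings F and E are each added to a phenol by SNAr with 4-fluoro-2,6-dimethoxybenzaldehyde followed by Baeyer–Villiger oxidation, so the formyl carbon becomes the next phenolic oxygen site.
- The strategy rests on ring D: D1 carries the oxygen to ring C, D2 the oxygen to ring E, D3–D5 hydroxyls and D6 hydrogen. The para oxygens at D2 and D5 enclose the vicinal oxygens at D3 and D4, which is the hydroquinone pattern of a ring grown from dimethyl squarate, so the C–C bond D1–D2 is disconnected.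
- Ring D comes from thermal ring expansion of a 2,3,4-trimethoxy-4-[(Z)-2-aryloxyvinyl]cyclobutenone. The carbinol oxygen is already a methyl ether, so D5 emerges as OMe and only the D2 hydroxyl is free for the next etherification.
- The cyclobutenone comes from dimethyl squarate and a lithium aryloxyacetylide (ABC phenol plus trichloroethylene), then semi-hydrogenation. The alkene is brought in as an alkyne because a 2-aryloxyvinyllithium with lithium anti to the aryloxide would fragment by β-elimination.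
- Rings A, B, C, E and F are bought as benzene rings; only ring D is constructed, after A–B–C are joined and before E and F are attached.

Key step: step 8

Assumption: 4-fluoro-2,6-dimethoxybenzaldehyde is taken as a catalogue compound (otherwise one step from 1-fluoro-3,5-dimethoxybenzene by lithiation between the methoxy groups and DMF); the carbinol-derived carbon of 15, 16 and 17 is racemic and is destroyed in step 8.

**Step 1**
Reactants: 1 2,4,6-trimethoxyphenol; 2 4-fluoro-2,6-dimethoxybenzaldehyde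
Product: 3 AB aldehyde 2,6-dimethoxy-4-(2,4,6-trimethoxyphenoxy)benzaldehyde
Conditions: Cs2CO3, DMSO, 110 °C, Ar
Reagents that add atoms: none
Why: Nucleophilic aromatic substitution (SNAr through a Meisenheimer adduct) in which the para formyl group activates the fluoride and the hindered phenoxide attacks a carbon flanked by two hydrogens, the methoxy groups being far poorer leaving groups.

**Step 2**
Reactants: 3 AB aldehyde
Product: 5 AB phenol 2,6-dimethoxy-4-(2,4,6-trimethoxyphenoxy)phenol, via aryl formate 4 (not isolated)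
Conditions: mCPBA, CH2Cl2, 0 °C to rt; NaHCO3 wash; then K2CO3 (cat.), MeOH, rt
Reagents that add atoms: mCPBA (3-chloroperoxybenzoic acid), OOC(=O)c1cccc(Cl)c1
Why: Baeyer–Villiger oxidation of an electron-rich benzaldehyde (Dakin-type), in which the 2,6-dimethoxyaryl group migrates in preference to hydrogen, followed by methanolysis of the formate to free the phenol.

**Step 3**
Reactants: 5 AB phenol; 2 4-fluoro-2,6-dimethoxybenzaldehyde
Product: 6 ABC aldehyde 4-[2,6-dimethoxy-4-(2,4,6-trimethoxyphenoxy)phenoxy]-2,6-dimethoxybenzaldehyde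
Conditions: Cs2CO3, DMSO, 110 °C, Ar
Reagents that add atoms: none
Why: The same SNAr as in step 1, with a 2,6-dimethoxyphenoxide of the same type as the nucleophile.

**Step 4**
Reactants: 6 ABC aldehyde
Product: 8 ABC phenol 4-[2,6-dimethoxy-4-(2,4,6-trimethoxyphenoxy)phenoxy]-2,6-dimethoxyphenol (its aryl group is called Ar below), via aryl formate 7 (not isolated)
Conditions: mCPBA, CH2Cl2, 0 °C to rt; NaHCO3 wash; then K2CO3 (cat.), MeOH, rt
Reagents that add atoms: mCPBA (3-chloroperoxybenzoic acid), OOC(=O)c1cccc(Cl)c1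
Why: Baeyer–Villiger oxidation and formate methanolysis as in step 2.

**Step 5**
Reactants: 8 ABC phenol; 9 trichloroethylene
Product: 11 Ar (E)-1,2-dichlorovinyl ether, via dichloroacetylene 10 (not isolated)
Conditions: K2CO3, DMF, 70 °C
Reagents that add atoms: none
Why: Base-induced dehydrochlorination of trichloroethylene followed by anti addition of the phenoxide to dichloroacetylene, the known route from phenols to 1,2-dichlorovinyl ethers, gives the E isomer.

**Step 6**
Reactants: 11 Ar (E)-1,2-dichlorovinyl ether; 12 dimethyl squarate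
Product: 16 4-[(Ar-oxy)ethynyl]-2,3,4-trimethoxycyclobut-2-en-1-one (racemic), via chloroethynyl ether 13 (not isolated), via lithium aryloxyacetylide 14 (not isolated), via lithium alkoxide 15 (not isolated)
Conditions: n-BuLi (2.05 equiv), THF, −78 to −40 °C; then 12, −78 °C; then MeOTf, −78 °C to rt
Reagents that add atoms: methyl trifluoromethanesulfonate (MeOTf), COS(=O)(=O)C(F)(F)F
Why: Deprotonation with β-elimination and chlorine–lithium exchange (the dichlorovinyl ether route to lithium alkynyl ethers) give an acetylide that adds 1,2 to one squarate carbonyl as lithium acetylides are known to do, and the tertiary alkoxide is O-methylated in the flask; the new carbinol carbon is racemic and is lost in step 8.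

**Step 7**
Reactants: 16 alkynyl cyclobutenone
Product: 17 4-[(Z)-2-(Ar-oxy)vinyl]-2,3,4-trimethoxycyclobut-2-en-1-one (racemic)
Conditions: H2 (1 atm), Pd/CaCO3 poisoned with Pb(OAc)2, quinoline, EtOAc, rt
Reagents that add atoms: none
Why: Lindlar-type semi-hydrogenation adds hydrogen syn to the ynol ether to give the Z enol ether, while the tetrasubstituted dimethoxy alkene of the cyclobutenone is not reduced.

**Step 8**
Reactants: 17 (Z)-aryloxyvinyl cyclobutenone
Product: 20 ring D phenol 6-(Ar-oxy)-2,3,4-trimethoxyphenol (D2 hydroxyl free; D3, D4, D5 methoxy), via dienylketene 18 (not isolated), via cyclohexadienone 19 (not isolated)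
Conditions: toluene (degassed, 0.01 M), 110 °C, Ar
Reagents that add atoms: none
Why: Heating breaks the C1–C4 bond of the cyclobutenone in a conrotatory 4π electrocyclic opening in which the donor methoxy group on C4 turns outward, so the aryloxyvinyl group turns inward and lies cis to the ketene in 18. Ring D then closes by a thermal disrotatory 6π electrocyclisation in which the ketene carbon (future D2) bonds to the aryloxy-bearing vinyl terminus (future D1), giving cyclohexa-2,4-dienone 19, whose enolisation aromatises the ring. The closest known reaction type is the thermal ring expansion of squarate-derived 4-alkenyl-4-alkoxy- or 4-hydroxycyclobutenones to hydroquinones and their monoethers (Moore rearrangement). No stereocentre is set: the racemic carbon of 17 and the transient sp3 carbon of 19 both become aromatic carbons, and the alkene geometry is erased. The step needs outward rotation of the C4 oxygen (secured by its donor character), bond formation at the oxygen-bearing vinyl carbon (fixed by the vinyl connectivity, with the concerted six-membered closure favoured over five-membered closure at the inner vinyl carbon in non-polar toluene) and a single free hydroxyl (secured because the C4 oxygen is already a methyl ether). The sp ketene terminus has no inward substituent, so the inward aryloxy group of the Z alkene should not block the closure.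

**Step 9**
Reactants: 20 ring D phenol; 2 4-fluoro-2,6-dimethoxybenzaldehyde
Product: 21 ABCDE aldehyde 4-[6-(Ar-oxy)-2,3,4-trimethoxyphenoxy]-2,6-dimethoxybenzaldehyde
Conditions: Cs2CO3, DMSO, 110 °C, Ar (rigorously degassed)
Reagents that add atoms: none
Why: SNAr of the only free phenoxide (D2) on the formyl-activated aryl fluoride, as in step 1.

**Step 10**
Reactants: 21 ABCDE aldehyde
Product: 23 ABCDE phenol 4-[6-(Ar-oxy)-2,3,4-trimethoxyphenoxy]-2,6-dimethoxyphenol, via aryl formate 22 (not isolated)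
Conditions: mCPBA (1.2 equiv), CH2Cl2, 0 °C; NaHCO3 wash; then K2CO3 (cat.), MeOH, rt
Reagents that add atoms: mCPBA (3-chloroperoxybenzoic acid), OOC(=O)c1cccc(Cl)c1
Why: Baeyer–Villiger oxidation of the 2,6-dimethoxybenzaldehyde is faster than peracid attack on the fully etherified electron-rich rings, and formate methanolysis frees the E4 phenol.

**Step 11**
Reactants: 23 ABCDE phenol; 2 4-fluoro-2,6-dimethoxybenzaldehyde
Product: 24 ABCDEF aldehyde 4-{4-[6-(Ar-oxy)-2,3,4-trimethoxyphenoxy]-2,6-dimethoxyphenoxy}-2,6-dimethoxybenzaldehyde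
Conditions: Cs2CO3, DMSO, 110 °C, Ar
Reagents that add atoms: none
Why: SNAr as in step 1; the fluoride-bearing carbon becomes F1 and the formyl carbon marks F4.

**Step 12**
Reactants: 24 ABCDEF aldehyde
Product: 26 hexamer monophenol 4-{4-[6-(Ar-oxy)-2,3,4-trimethoxyphenoxy]-2,6-dimethoxyphenoxy}-2,6-dimethoxyphenol (fourteen methoxy groups; F4 hydroxyl free), via aryl formate 25 (not isolated)
Conditions: mCPBA (1.2 equiv), CH2Cl2, 0 °C; NaHCO3 wash; then K2CO3 (cat.), MeOH, rt
Reagents that add atoms: mCPBA (3-chloroperoxybenzoic acid), OOC(=O)c1cccc(Cl)c1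
Why: Baeyer–Villiger oxidation and formate methanolysis as in step 2 install the third oxygen of ring F.

**Step 13**
Reactants: 26 hexamer monophenol
Product: 27 CNP0175585.0 (target)
Conditions: BBr3 (excess), CH2Cl2, −78 °C to rt, Ar; then MeOH/H2O, 0 °C
Reagents that add atoms: none
Why: Lewis-acid cleavage of aryl methyl ethers with BBr3 (bromide attacks the methyl group of the boron-complexed ether) should remove all fourteen methyl groups while the diaryl ether bonds, which offer no sp3 carbon, stay intact; oxygen is excluded because rings D and F are pyrogallol-type.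

**Compound list**
1 | 2,4,6-trimethoxyphenol | COc1cc(OC)c(O)c(OC)c1 | starting material
2 | 4-fluoro-2,6-dimethoxybenzaldehyde | COc1cc(F)cc(OC)c1C=O | starting material
3 | AB aldehyde, 2,6-dimethoxy-4-(2,4,6-trimethoxyphenoxy)benzaldehyde | COc1cc(OC)c(Oc2cc(OC)c(C=O)c(OC)c2)c(OC)c1 | intermediate
4 | AB aryl formate | COc1cc(OC)c(Oc2cc(OC)c(OC=O)c(OC)c2)c(OC)c1 | intermediate (not isolated)
5 | AB phenol, 2,6-dimethoxy-4-(2,4,6-trimethoxyphenoxy)phenol | COc1cc(OC)c(Oc2cc(OC)c(O)c(OC)c2)c(OC)c1 | intermediate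
6 | ABC aldehyde | COc1cc(OC)c(Oc2cc(OC)c(Oc3cc(OC)c(C=O)c(OC)c3)c(OC)c2)c(OC)c1 | intermediate
7 | ABC aryl formate | COc1cc(OC)c(Oc2cc(OC)c(Oc3cc(OC)c(OC=O)c(OC)c3)c(OC)c2)c(OC)c1 | intermediate (not isolated)
8 | ABC phenol (ArOH) | COc1cc(OC)c(Oc2cc(OC)c(Oc3cc(OC)c(O)c(OC)c3)c(OC)c2)c(OC)c1 | intermediate
9 | trichloroethylene | ClC=C(Cl)Cl | starting material
10 | dichloroacetylene | ClC#CCl | intermediate (not isolated)
11 | Ar (E)-1,2-dichlorovinyl ether | COc1cc(OC)c(Oc2cc(OC)c(Oc3cc(OC)c(O/C(Cl)=C\Cl)c(OC)c3)c(OC)c2)c(OC)c1 | intermediate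
12 | dimethyl squarate | COC1=C(OC)C(=O)C1=O | starting material
13 | Ar chloroethynyl ether | COc1cc(OC)c(Oc2cc(OC)c(Oc3cc(OC)c(OC#CCl)c(OC)c3)c(OC)c2)c(OC)c1 | intermediate (not isolated)
14 | lithium (Ar-oxy)acetylide | COc1cc(OC)c(Oc2cc(OC)c(Oc3cc(OC)c(OC#C[Li])c(OC)c3)c(OC)c2)c(OC)c1 | intermediate (not isolated)
15 | lithium 1-[(Ar-oxy)ethynyl]-2,3-dimethoxy-4-oxocyclobut-2-en-1-olate (racemic) | COc1cc(OC)c(Oc2cc(OC)c(Oc3cc(OC)c(OC#CC4(O[Li])C(=O)C(OC)=C4OC)c(OC)c3)c(OC)c2)c(OC)c1 | intermediate (not isolated)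
16 | 4-[(Ar-oxy)ethynyl]-2,3,4-trimethoxycyclobut-2-en-1-one (racemic) | COc1cc(OC)c(Oc2cc(OC)c(Oc3cc(OC)c(OC#CC4(OC)C(=O)C(OC)=C4OC)c(OC)c3)c(OC)c2)c(OC)c1 | intermediate
17 | 4-[(Z)-2-(Ar-oxy)vinyl]-2,3,4-trimethoxycyclobut-2-en-1-one (racemic), key-step precursor | COc1cc(OC)c(Oc2cc(OC)c(Oc3cc(OC)c(O/C=C\C4(OC)C(=O)C(OC)=C4OC)c(OC)c3)c(OC)c2)c(OC)c1 | intermediate
18 | (3Z,5Z)-6-(Ar-oxy)-2,3,4-trimethoxyhexa-1,3,5-trien-1-one (dienylketene) | COc1cc(OC)c(Oc2cc(OC)c(Oc3cc(OC)c(O/C=C\C(OC)=C(OC)/C(OC)=C=O)c(OC)c3)c(OC)c2)c(OC)c1 | intermediate (not isolated)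
19 | 6-(Ar-oxy)-2,3,4-trimethoxycyclohexa-2,4-dien-1-one (racemic) | COc1cc(OC)c(Oc2cc(OC)c(Oc3cc(OC)c(OC4C=C(OC)C(OC)=C(OC)C4=O)c(OC)c3)c(OC)c2)c(OC)c1 | intermediate (not isolated)
20 | ring D phenol, 6-(Ar-oxy)-2,3,4-trimethoxyphenol, key-step product | COc1cc(OC)c(Oc2cc(OC)c(Oc3cc(OC)c(Oc4cc(OC)c(OC)c(OC)c4O)c(OC)c3)c(OC)c2)c(OC)c1 | intermediate
21 | ABCDE aldehyde | COc1cc(OC)c(Oc2cc(OC)c(Oc3cc(OC)c(Oc4cc(OC)c(OC)c(OC)c4Oc4cc(OC)c(C=O)c(OC)c4)c(OC)c3)c(OC)c2)c(OC)c1 | intermediate
22 | ABCDE aryl formate | COc1cc(OC)c(Oc2cc(OC)c(Oc3cc(OC)c(Oc4cc(OC)c(OC)c(OC)c4Oc4cc(OC)c(OC=O)c(OC)c4)c(OC)c3)c(OC)c2)c(OC)c1 | intermediate (not isolated)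
23 | ABCDE phenol | COc1cc(OC)c(Oc2cc(OC)c(Oc3cc(OC)c(Oc4cc(OC)c(OC)c(OC)c4Oc4cc(OC)c(O)c(OC)c4)c(OC)c3)c(OC)c2)c(OC)c1 | intermediate
24 | ABCDEF aldehyde | COc1cc(OC)c(Oc2cc(OC)c(Oc3cc(OC)c(Oc4cc(OC)c(OC)c(OC)c4Oc4cc(OC)c(Oc5cc(OC)c(C=O)c(OC)c5)c(OC)c4)c(OC)c3)c(OC)c2)c(OC)c1 | intermediate
25 | ABCDEF aryl formate | COc1cc(OC)c(Oc2cc(OC)c(Oc3cc(OC)c(Oc4cc(OC)c(OC)c(OC)c4Oc4cc(OC)c(Oc5cc(OC)c(OC=O)c(OC)c5)c(OC)c4)c(OC)c3)c(OC)c2)c(OC)c1 | intermediate (not isolated)
26 | hexamer monophenol (tetradecamethyl ether of the target, F4 hydroxyl free) | COc1cc(OC)c(Oc2cc(OC)c(Oc3cc(OC)c(Oc4cc(OC)c(OC)c(OC)c4Oc4cc(OC)c(Oc5cc(OC)c(O)c(OC)c5)c(OC)c4)c(OC)c3)c(OC)c2)c(OC)c1 | intermediate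
27 | CNP0175585.0 | Oc1cc(O)c(Oc2cc(O)c(Oc3cc(O)c(Oc4cc(O)c(O)c(O)c4Oc4cc(O)c(Oc5cc(O)c(O)c(O)c5)c(O)c4)c(O)c3)c(O)c2)c(O)c1 | target

**Totals**
Total step count: 13. Longest linear sequence: 13 steps (1 to 27).

**Steps most likely to fail**

Step 8. The dienylketene may close at the nucleophilic inner vinyl carbon to a five-membered zwitterion, or close slowly because the aryloxy group points inward, so that the ketene is lost to dimerisation or adventitious nucleophiles. Fallback, setting out from 8 and returning at 20: ring D is taken from a benzene ring instead of the squarate. 5-Bromo-1,2,3-trimethoxybenzene is formylated at its only free (equivalent) positions by Rieche formylation (Cl2CHOMe, TiCl4, CH2Cl2, 0 °C) to 6-bromo-2,3,4-trimethoxybenzaldehyde F1. Ullmann etherification of 8 with the ortho-formyl-activated bromide (CuI, N,N-dimethylglycine, Cs2CO3, 1,4-dioxane, 100 °C) gives 6-(Ar-oxy)-2,3,4-trimethoxybenzaldehyde F2. Baeyer–Villiger oxidation with mCPBA to the aryl formate F3 and methanolysis then deliver 20.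

Step 9. Substitution by the crowded D2 phenoxide (flanked by the Ar-oxy and a methoxy group) may be slow, and the pentaoxygenated phenoxide may be oxidised to a quinone by traces of air at 110 °C. Fallback, setting out from 20 and returning at 21: the ether bond is made by copper catalysis instead of addition–elimination, coupling 20 with purchased 4-bromo-2,6-dimethoxybenzaldehyde (CuI, N,N-dimethylglycine, Cs2CO3, 1,4-dioxane, 90 °C, Ullmann etherification). No new compound is made on the way.

Step 13. Cleavage of fourteen ethers may stall at partly methylated stages, and the free polyphenol may degrade oxidatively during aqueous isolation. Fallback, setting out from 26 and returning at 27: the ethers are cleaved by the push–pull system AlBr3 in ethanethiol (the thiol takes the methyl groups). The crude polyphenol is not isolated but acetylated in the same flask (Ac2O, pyridine) to the pentadecaacetate of the target F4, which is stable to air and can be purified on silica. Acid-catalysed methanolysis (HCl in degassed MeOH, rt) then releases 27.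

**Further compounds**
F1 | step 8 | 6-bromo-2,3,4-trimethoxybenzaldehyde | COc1cc(Br)c(C=O)c(OC)c1OC
F2 | step 8 | 6-(Ar-oxy)-2,3,4-trimethoxybenzaldehyde | COc1cc(OC)c(Oc2cc(OC)c(Oc3cc(OC)c(Oc4cc(OC)c(OC)c(OC)c4C=O)c(OC)c3)c(OC)c2)c(OC)c1
F3 | step 8 | 6-(Ar-oxy)-2,3,4-trimethoxyphenyl formate | COc1cc(OC)c(Oc2cc(OC)c(Oc3cc(OC)c(Oc4cc(OC)c(OC)c(OC)c4OC=O)c(OC)c3)c(OC)c2)c(OC)c1
F0 | step 9 | none | none
F4 | step 13 | pentadecaacetate of the target | CC(=O)Oc1cc(OC(C)=O)c(Oc2cc(OC(C)=O)c(Oc3cc(OC(C)=O)c(Oc4cc(OC(C)=O)c(OC(C)=O)c(OC(C)=O)c4Oc4cc(OC(C)=O)c(Oc5cc(OC(C)=O)c(OC(C)=O)c(OC(C)=O)c5)c(OC(C)=O)c4)c(OC(C)=O)c3)c(OC(C)=O)c2)c(OC(C)=O)c1
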